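The route is built on disconnecting the C19–C20 bond at the spiro atom (atoms numbered in target-SMILES order). C20 is shared by rings B and C. One neighbour is C2, the carbon of the exocyclic methylene group and therefore a ketone in disguise. The other is the ether carbon C7. Together these form an aldol-type array, a β-hydroxy ketone with a fully substituted α-carbon. One Lewis-acid semipinacol shift builds it. A C20–C7 epoxide opens at C20 while C19 moves from carbinol C2 to C20. This contracts a seven-membered ring to ring B, fixes the spiro centre, and releases the C2 ketone and C7 hydroxyl. The precursor is a fused 6-7-6 syn-epoxy cycloheptanol.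

Key step: step 19

Remark on numbering: C1 is the exocyclic CH2, followed by C2–C5, O6, C7–C11, Br12, C13–C16, O17 and C18–C23. Ring A is C9, C11, C13, C14, C15, C18. Ring B is C7, C8, C9, C18, C19, C20. Ring C is C2–C5, C21, C20. Ring D is C5, O6, C7, C20, C21. β is the face of ring A that carries the C10 methyl group, and α is the opposite face.

Assumption: the antipode of the chiral ligand in step 2 is chosen so that the (6S,7R) adduct results. Compounds 1 and 17 are commercial.

Step 1
Reactants: 1 geranyl acetate
Product: 2 (2E,6E)-8-hydroxy-3,7-dimethylocta-2,6-dien-1-yl acetate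
Conditions: SeO2 (cat.), t-BuOOH, salicylic acid (cat.), CH2Cl2, 0 °C to rt
Reagents that add atoms: tert-butyl hydroperoxide, CC(C)(C)OO
Why: Catalytic SeO2 allylic oxidation (ene reaction, then a [2,3]-sigmatropic shift) should hydroxylate the E-methyl group of the electron-richer 6,7-alkene, because the 2,3-alkene is deactivated by its allylic acetate.

Step 2
Reactants: 2 (2E,6E)-8-hydroxy-3,7-dimethylocta-2,6-dien-1-yl acetate
Product: 3 (2E,6S,7R)-6-bromo-7-chloro-8-hydroxy-3,7-dimethyloct-2-en-1-yl acetate
Conditions: N-bromosuccinimide, ClTi(OiPr)3, enantiopure tridentate salicylaldimine–amino alcohol ligand (20 mol %), hexanes, −20 °C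
Reagents that add atoms: N-bromosuccinimide, O=C1CCC(=O)N1Br; chlorotitanium triisopropoxide, CC(C)O[Ti](Cl)(OC(C)C)OC(C)C
Why: In this titanium-mediated catalytic enantioselective bromochlorination of an allylic alcohol, the alkoxide-bound chiral complex confines the reaction to the 6,7-alkene and delivers chloride anti to the bromonium ion at the tertiary carbon, so the ligand and the E geometry set C11 (S, bearing Br) and the C9 chloride.

Step 3
Reactants: 3 (2E,6S,7R)-6-bromo-7-chloro-8-hydroxy-3,7-dimethyloct-2-en-1-yl acetate
Product: 4 (2E,6S,7R)-6-bromo-8-(tert-butyldimethylsilyloxy)-7-chloro-3,7-dimethyloct-2-en-1-yl acetate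
Conditions: t-BuMe2SiCl, imidazole, CH2Cl2, 0 °C to rt
Reagents that add atoms: tert-butyldimethylsilyl chloride, CC(C)(C)[Si](C)(C)Cl
Why: Standard silylation under weakly basic conditions does not close the chlorohydrin to an epoxide, and a silyl ether is chosen because it cannot act as a neighbouring group towards C9.

Step 4
Reactants: 4 (2E,6S,7R)-6-bromo-8-(tert-butyldimethylsilyloxy)-7-chloro-3,7-dimethyloct-2-en-1-yl acetate
Product: 6 ring A hydroxy acetate (C15 α-equatorial OH; β-axial CH3), via acetoxonium chloride 5 (not isolated)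
Conditions: (CF3)2CHOH, 23 °C; then H2O
Reagents that add atoms: water, O
Why: In this enantiospecific solvolytic bromonium–olefin cyclisation, the ionising solvent removes the tertiary chloride with anchimeric help from bromine, the E-2,3-alkene opens the bromonium ion at C9 through a chair transition state (6-endo; Br, C8 and C19 equatorial, which sets C9 and C18 from C11), and the acetate carbonyl traps the C15 cation anti to the new bond before water cleaves the acetoxonium ion.

Step 5
Reactants: 6 ring A hydroxy acetate
Product: 7 ring A exocyclic alkene (C15=C16) acetate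
Conditions: SOCl2, pyridine, −20 to 0 °C
Reagents that add atoms: none
Why: This is an E2 dehydration through the chlorosulfite; the equatorial leaving group at C15 has no antiperiplanar ring hydrogen, so the proton should be lost from the axial methyl group to give the exocyclic alkene, which also erases the wrongly configured C15.

Step 6
Reactants: 7 ring A exocyclic alkene acetate
Product: 9 ring A C15 ketone, via secondary ozonide 8 (not isolated)
Conditions: O3, CH2Cl2, −78 °C; then Me2S
Reagents that add atoms: ozone, [O-][O+]=O
Why: Ozonolysis with reductive work-up cleaves the only alkene and leaves the bromide, acetate and silyl ether untouched.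

Step 7
Reactants: 9 ring A C15 ketone
Product: 10 ring A diol (C15 β-axial OH; α-equatorial CH3; C19 OH)
Conditions: MeMgBr (5 equiv), LaCl3·2LiCl (0.3 equiv), THF, −20 to 0 °C
Reagents that add atoms: methylmagnesium bromide, C[Mg]Br
Why: In this lanthanide-assisted Grignard 1,2-addition, the β-axial C10 methyl group blocks axial approach as in 3,3,5-trimethylcyclohexanone, so methyl should enter equatorially from the α face to give the β-axial tertiary alcohol (C15 R), while excess reagent removes the acetate.

Step 8
Reactants: 10 ring A diol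
Product: 11 ring A C19 iodide (C15 OH free; C8 OTBS)
Conditions: I2, PPh3, imidazole, CH2Cl2, 0 °C to rt
Reagents that add atoms: iodine, II
Why: Appel-type iodination is selective for the primary C19 hydroxyl, because the tertiary alcohol cannot be displaced through an alkoxyphosphonium salt.

Step 9
Reactants: 11 ring A C19 iodide
Product: 12 ring A iodo diol (C8 OH; C15 OH)
Conditions: HF·pyridine, THF–pyridine, 0 °C to rt
Reagents that add atoms: none
Why: Acidic fluoride desilylation frees the primary alcohol without forming an alkoxide that could displace the C19 iodide.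

Step 10
Reactants: 12 ring A iodo diol
Product: 13 ring A C8 aldehyde
Conditions: Dess–Martin periodinane, CH2Cl2, rt
Reagents that add atoms: none
Why: Dess–Martin oxidation gives a neopentyl aldehyde with no α-hydrogen, which can therefore neither epimerise nor lose HBr.

Step 11
Reactants: 13 ring A C8 aldehyde
Product: 14 ring A C8 aldehyde C15 triethylsilyl ether
Conditions: Et3SiOTf, 2,6-lutidine, CH2Cl2, −78 to 0 °C
Reagents that add atoms: triethylsilyl trifluoromethanesulfonate, CC[Si](CC)(CC)OS(=O)(=O)C(F)(F)F
Why: Silyl triflate silylation is reactive enough for the hindered axial tertiary alcohol, and the non-enolisable aldehyde cannot form an enol silane.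

Step 12
Reactants: 14 ring A C8 aldehyde C15 triethylsilyl ether
Product: 16 ring A aldehyde (C7 formyl on C8; C19 iodide; C15 OTES), via methyl enol ether 15 (not isolated)
Conditions: MeOCH2PPh3Cl, KN(SiMe3)2, THF, 0 °C; then TsOH·H2O (cat.), acetone–H2O, 0 °C
Reagents that add atoms: (methoxymethyl)triphenylphosphonium chloride, COC[P+](c1ccccc1)(c1ccccc1)c1ccccc1.[Cl-]; water, O
Why: Wittig methoxymethylenation followed by mild hydrolysis of the enol ether is the standard one-carbon homologation of a hindered aldehyde and introduces C7, and the hindered tertiary silyl ether should survive the brief acid treatment.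

Step 13
Reactants: 17 methyl 3,3-dimethylpent-4-enoate
Product: 18 N-methoxy-N,3,3-trimethylpent-4-enamide
Conditions: MeNH(OMe)·HCl, i-PrMgCl, THF, −20 °C
Reagents that add atoms: N,O-dimethylhydroxylamine hydrochloride, CNOC.Cl
Why: This is Weinreb amide formation by aminolysis of the ester with the magnesium amide.

Step 14
Reactants: 18 N-methoxy-N,3,3-trimethylpent-4-enamide; 16 ring A aldehyde
Product: 22 (Z)-α,β-unsaturated Weinreb amide (C20=C7; C8 cis to C2), via lithium enolate 19 (not isolated), via lithium aldolate 20 (not isolated), via mesylate 21 (not isolated)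
Conditions: LiN(i-Pr)2, THF, −78 °C; 16; MsCl, −78 to 0 °C; DBU, rt to 40 °C
Reagents that add atoms: none
Why: This aldol condensation runs as amide-enolate addition (only C20 can be deprotonated), mesylation of the aldolate and base-induced β-elimination, and allylic strain against the tert-alkyl group C21 should place C8 cis to C2, the geometry the later ring closure needs.

Step 15
Reactants: 22 (Z)-α,β-unsaturated Weinreb amide
Product: 23 allyl ketone (C3–C4 allyl on C2; vinyl on C21)
Conditions: allylMgBr, THF, −78 to 0 °C; then aq NH4Cl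
Reagents that add atoms: allylmagnesium bromide, C=CC[Mg]Br
Why: In the Weinreb ketone synthesis the chelated tetrahedral adduct stops after one addition and releases the β,γ-unsaturated ketone only on a mildly acidic quench, so the allyl group is not moved into conjugation.

Step 16
Reactants: 23 allyl ketone
Product: 24 ring C enone (Z)-6-alkylidene-5,5-dimethylcyclohex-3-en-1-one
Conditions: second-generation Grubbs catalyst (5 mol %), 1,4-benzoquinone (10 mol %), CH2Cl2, 40 °C
Reagents that add atoms: none
Why: Ring-closing metathesis of the two monosubstituted alkenes closes ring C and places the alkene unambiguously at C4=C5 under neutral conditions, while the trisubstituted enone alkene stays out and benzoquinone suppresses hydride-induced isomerisation.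

Step 17
Reactants: 24 ring C enone
Product: 26 trans-fused 6-7-6 allylic alcohol (C2 α-OH; C20=C7; C4=C5), via primary alkyllithium 25 (not isolated)
Conditions: t-BuLi (2.1 equiv), Et2O–pentane, −78 °C, high dilution; then H2O
Reagents that add atoms: none
Why: Iodine–lithium exchange at the primary iodide, far faster than attack on the ketone or the secondary bromide, is followed by intramolecular 1,2-addition (7-exo-trig), in which the trans-diequatorial C8 and C19 arms of ring A impose a chair-like cycloheptene transition state where C3 must stay pseudo-equatorial, so the alkoxide ends pseudo-axial on the α face and ring A sets C2.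

Step 18
Reactants: 26 trans-fused 6-7-6 allylic alcohol
Product: 27 syn-epoxy cycloheptanol (α-epoxide C20–C7; C2 α-OH)
Conditions: VO(acac)2 (5 mol %), t-BuOOH, CH2Cl2, 0 °C
Reagents that add atoms: tert-butyl hydroperoxide, CC(C)(C)OO
Why: Hydroxyl-directed vanadium-catalysed epoxidation delivers oxygen to C20=C7 from the face of the pseudo-axial C2 hydroxyl, which sets C7 and C20 syn to it, while the merely homoallylic, hindered, disubstituted C4=C5 alkene reacts much more slowly.

Step 19
Reactants: 27 syn-epoxy cycloheptanol
Product: 28 spiro β-hydroxy ketone (C2 ketone; C7 α-OH; C4=C5)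
Conditions: BF3·OEt2 (0.5 equiv), CH2Cl2, −78 °C
Reagents that add atoms: none
Why: BF3 binds the epoxide oxygen and loosens its bond to the tertiary C20; as charge builds there, the C2–C19 σ bond shifts to C20 and the C2 hydroxyl collapses to the ketone, which is a semipinacol rearrangement of a 2,3-epoxy alcohol, a known route to β-hydroxy ketones with a quaternary α-carbon that includes ring-contracting cases. Ring B is formed not by a cyclisation but by contraction of the seven-membered ring through this suprafacial 1,2-alkyl shift, with C19–C20 as the one new skeletal bond. The only new stereocentre, spiro C20, arises by inversion at the epoxide carbon, so it is dictated by the α-epoxide from step 18, and C7 keeps its oxygen and its configuration. The step needs C19 to migrate rather than C3, a C21 methyl group or H7; trans-fused ring A holds the cycloheptane in a chair-like form in which C19 is axial on ring C and antiperiplanar to C20–O while C2–C3 is gauche to it, and only a shift from C2 is rewarded by carbonyl formation. At −78 °C the silyl ether, the equatorial neopentyl bromide and the unconjugated C4=C5 alkene should remain untouched.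

Step 20
Reactants: 28 spiro β-hydroxy ketone
Product: 30 tetracyclic ether ketone (rings A–D; C2 ketone), via organomercury trifluoroacetate 29 (not isolated)
Conditions: Hg(OCOCF3)2, MeCN, 0 °C; then NaBH4, aq NaOH, −20 °C, short contact
Reagents that add atoms: none
Why: Intramolecular oxymercuration (5-exo-trig, anti addition) lets the C7 hydroxyl reach only C5 and only from the face on which C7 sits, which fixes C5 (S), and the very fast reductive demercuration should outrun reduction of the ketone flanked by the spiro carbon.

Step 21
Reactants: 30 tetracyclic ether ketone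
Product: 31 target C15 triethylsilyl ether
Conditions: Cp2TiMe2, toluene, 70 °C, dark
Reagents that add atoms: dimethyltitanocene, C[Ti](C)(C1C=CC=C1)C1C=CC=C1
Why: Petasis methylenation uses a non-basic titanium methylidene that converts hindered, enolisable ketones into methylene compounds without touching the bromide.

Step 22
Reactants: 31 target C15 triethylsilyl ether
Product: 32 CNP0412361.2 (target)
Conditions: Bu4NF, THF, rt
Reagents that add atoms: none
Why: Fluoride desilylation frees the tertiary alcohol under non-acidic conditions that endanger neither the exocyclic alkene nor the bromide, which has no antiperiplanar hydrogen.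

Compound list
1 | geranyl acetate | CC(C)=CCC/C(C)=C/COC(C)=O | starting material
2 | (2E,6E)-8-hydroxy-3,7-dimethylocta-2,6-dien-1-yl acetate | OC/C(C)=C/CC/C(C)=C/COC(C)=O | intermediate
3 | (2E,6S,7R)-6-bromo-7-chloro-8-hydroxy-3,7-dimethyloct-2-en-1-yl acetate | OC[C@](Cl)(C)[C@@H](Br)CC/C(C)=C/COC(C)=O | intermediate
4 | 8-O-tert-butyldimethylsilyl ether of 3 | CC(C)(C)[Si](C)(C)OC[C@](Cl)(C)[C@@H](Br)CC/C(C)=C/COC(C)=O | intermediate
5 | trans-fused acetoxonium chloride (2-methyl-1,3-dioxan-2-ylium spanning O–C15 and O–C19 of ring A) | CC(C)(C)[Si](C)(C)OC[C@]1(C)[C@@H](Br)CC[C@]2(C)OC(C)=[O+]C[C@@H]12.[Cl-] | intermediate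
6 | ring A hydroxy acetate: C9 β-axial CH3 and α-equatorial CH2OTBS, C11 equatorial Br, C15 α-equatorial OH and β-axial CH3, C18 equatorial CH2OAc | CC(C)(C)[Si](C)(C)OC[C@]1(C)[C@@H](Br)CC[C@](C)(O)[C@H]1COC(C)=O | intermediate
7 | ring A exocyclic alkene (C15=C16), otherwise as 6 | CC(C)(C)[Si](C)(C)OC[C@]1(C)[C@@H](Br)CCC(=C)[C@H]1COC(C)=O | intermediate
8 | spiro secondary ozonide at C15 (epimers) | CC(C)(C)[Si](C)(C)OC[C@]1(C)[C@@H](Br)CCC2(OCOO2)[C@H]1COC(C)=O | intermediate
9 | ring A C15 ketone (C18 equatorial CH2OAc) | CC(C)(C)[Si](C)(C)OC[C@]1(C)[C@@H](Br)CCC(=O)[C@H]1COC(C)=O | intermediate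
10 | ring A diol: C15 β-axial OH and α-equatorial CH3, C18 equatorial CH2OH, C8 OTBS | CC(C)(C)[Si](C)(C)OC[C@]1(C)[C@@H](Br)CC[C@@](C)(O)[C@H]1CO | intermediate
11 | ring A C19 iodide, C15 OH, C8 OTBS | CC(C)(C)[Si](C)(C)OC[C@]1(C)[C@@H](Br)CC[C@@](C)(O)[C@H]1CI | intermediate
12 | ring A iodo diol (C8 OH, C15 OH) | OC[C@]1(C)[C@@H](Br)CC[C@@](C)(O)[C@H]1CI | intermediate
13 | ring A C8 aldehyde, C15 OH, C19 iodide | O=C[C@]1(C)[C@@H](Br)CC[C@@](C)(O)[C@H]1CI | intermediate
14 | ring A C8 aldehyde, C15 OTES, C19 iodide | O=C[C@]1(C)[C@@H](Br)CC[C@@](C)(O[Si](CC)(CC)CC)[C@H]1CI | intermediate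
15 | methyl enol ether C8=C7–OMe (E/Z) | COC=C[C@]1(C)[C@@H](Br)CC[C@@](C)(O[Si](CC)(CC)CC)[C@H]1CI | intermediate
16 | ring A aldehyde: C9–CH2–CHO (C8, C7), C15 OTES, C19 iodide | O=CC[C@]1(C)[C@@H](Br)CC[C@@](C)(O[Si](CC)(CC)CC)[C@H]1CI | intermediate
17 | methyl 3,3-dimethylpent-4-enoate | C=CC(C)(C)CC(=O)OC | starting material
18 | N-methoxy-N,3,3-trimethylpent-4-enamide | C=CC(C)(C)CC(=O)N(C)OC | intermediate
19 | lithium enolate of 18 | C=CC(C)(C)C=C(O[Li])N(C)OC | intermediate
20 | lithium aldolate (C7 O–Li, C20 H; diastereomers) | C=CC(C)(C)C(C(=O)N(C)OC)C(O[Li])C[C@]1(C)[C@@H](Br)CC[C@@](C)(O[Si](CC)(CC)CC)[C@H]1CI | intermediate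
21 | C7 mesylate (diastereomers) | C=CC(C)(C)C(C(=O)N(C)OC)C(OS(C)(=O)=O)C[C@]1(C)[C@@H](Br)CC[C@@](C)(O[Si](CC)(CC)CC)[C@H]1CI | intermediate
22 | (Z)-α,β-unsaturated Weinreb amide, C20=C7, C8 cis to C2, C20 bearing CMe2CH=CH2 | C=CC(C)(C)/C(C(=O)N(C)OC)=C/C[C@]1(C)[C@@H](Br)CC[C@@](C)(O[Si](CC)(CC)CC)[C@H]1CI | intermediate
23 | (Z)-allyl ketone (allyl on C2), otherwise as 22 | C=CC(C)(C)/C(C(=O)CC=C)=C/C[C@]1(C)[C@@H](Br)CC[C@@](C)(O[Si](CC)(CC)CC)[C@H]1CI | intermediate
24 | ring C enone: (Z)-6-alkylidene-5,5-dimethylcyclohex-3-en-1-one carrying ring A through C7–C8 | O=C1CC=CC(C)(C)/C1=C/C[C@]2(C)[C@@H](Br)CC[C@@](C)(O[Si](CC)(CC)CC)[C@H]2CI | intermediate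
25 | primary alkyllithium at C19 | O=C1CC=CC(C)(C)/C1=C/C[C@]2(C)[C@@H](Br)CC[C@@](C)(O[Si](CC)(CC)CC)[C@H]2C[Li] | intermediate
26 | trans-fused 6-7-6 allylic alcohol: C2 α-OH, C20=C7, C4=C5, C15 OTES | O[C@]12CC=CC(C)(C)C1=CC[C@]3(C)[C@@H](Br)CC[C@@](C)(O[Si](CC)(CC)CC)[C@H]3C2 | intermediate
27 | syn-epoxy cycloheptanol: α-epoxide C20–C7, C2 α-OH (key-step precursor) | O[C@]12CC=CC(C)(C)[C@]13O[C@@H]3C[C@]4(C)[C@@H](Br)CC[C@@](C)(O[Si](CC)(CC)CC)[C@H]4C2 | intermediate
28 | spiro β-hydroxy ketone: C2 ketone, spiro C20, C7 α-equatorial OH, C4=C5 (key-step product) | O=C1CC=CC(C)(C)[C@@]12C[C@@H]3[C@](C)(O[Si](CC)(CC)CC)CC[C@H](Br)[C@@]3(C)C[C@H]2O | intermediate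
29 | organomercury trifluoroacetate: ring D closed, Hg on C4 trans to O6 | O=C1C[C@@H]([Hg]OC(=O)C(F)(F)F)[C@@H]2O[C@@H]3C[C@]4(C)[C@@H](Br)CC[C@@](C)(O[Si](CC)(CC)CC)[C@H]4C[C@]13C2(C)C | intermediate
30 | tetracyclic ether ketone (C2 ketone, C15 OTES) | O=C1CC[C@@H]2O[C@@H]3C[C@]4(C)[C@@H](Br)CC[C@@](C)(O[Si](CC)(CC)CC)[C@H]4C[C@]13C2(C)C | intermediate
31 | target C15 triethylsilyl ether | C=C1CC[C@@H]2O[C@@H]3C[C@]4(C)[C@@H](Br)CC[C@@](C)(O[Si](CC)(CC)CC)[C@H]4C[C@]13C2(C)C | intermediate
32 | CNP0412361.2, configuration 5S,7R,9S,11S,15R,18S,20R in the numbering used here | C=C1CC[C@@H]2O[C@@H]3C[C@]4(C)[C@@H](Br)CC[C@@](C)(O)[C@H]4C[C@]13C2(C)C | target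

Total step count: 22. Longest linear sequence: 21 steps, from 1 to 32 through steps 1–12 and 14–22. Step 13 is the side branch.

The three steps most likely to fail are 19, 17 and 4.

Step 19. The shift may go astray in several ways. The ring C bond C2–C3 or a C21 methyl group may migrate, or H7 may move to C20. The Lewis acid may also bind the free C2 hydroxyl and ionise that tertiary allylic-type centre.
- The fallback sets out from 27. The C2 hydroxyl is capped with Me3SiOTf and 2,6-lutidine to give the epoxy trimethylsilyl ether F1.
- F1 is rearranged with the bulky monodentate Lewis acid MeAl(OC6H2-4-Br-2,6-t-Bu2)2 in CH2Cl2 at −78 °C. This is the epoxy silyl ether variant of the rearrangement: only the epoxide oxygen can be activated, and the silyl group passes to the C7 oxygen. It gives the β-silyloxy ketone F2.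
- Citric acid in methanol removes only the trimethylsilyl group, and the route is rejoined at 28.

Step 17. Proton transfer from the C3 methylene group, which is activated by both the ketone and the alkene, to the alkyllithium or to t-BuLi may compete with ring closure. Direct attack of t-BuLi on the carbonyl group may interfere as well.
- The fallback sets out from 24 and replaces the carbanion by a reductive Barbier coupling. Samarium diiodide SmI2 (2.5 equiv) with catalytic NiI2 in THF at 0 °C forms a far less basic organosamarium species in the presence of the ketone.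
- This species adds through the same chair-like arrangement, and the route is rejoined at 26. No new isolable compound is made.

Step 4. Capture of the C15 cation by the acetate may be incomplete. Proton loss to the useless endocyclic alkene or trapping by the solvent may then take over.
- The fallback sets out from 4 and installs a stronger internal nucleophile. K2CO3 in methanol at 0 °C gives the allylic alcohol F3, and Boc2O with DMAP gives the tert-butyl carbonate F4.
- Solvolysis in (CF3)2CHOH then ends with attack of the carbonate carbonyl and loss of isobutene. It gives the trans-fused cyclic carbonate F5.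
- K2CO3 in methanol opens F5 to the diol F6. Selective acetylation of the primary hydroxyl (Ac2O, pyridine, 0 °C) brings the route back at 6.

Further compounds
F1 | step 19 | C2 O-trimethylsilyl ether of epoxy alcohol 27 | C[Si](C)(C)O[C@]12CC=CC(C)(C)[C@]13O[C@@H]3C[C@]4(C)[C@@H](Br)CC[C@@](C)(O[Si](CC)(CC)CC)[C@H]4C2
F2 | step 19 | C7 O-trimethylsilyl ether of spiro ketone 28 | O=C1CC=CC(C)(C)[C@@]12C[C@@H]3[C@](C)(O[Si](CC)(CC)CC)CC[C@H](Br)[C@@]3(C)C[C@H]2O[Si](C)(C)C
F0 | step 17 | none | none
F3 | step 4 | (2E,6S,7R)-6-bromo-8-(tert-butyldimethylsilyloxy)-7-chloro-3,7-dimethyloct-2-en-1-ol | CC(C)(C)[Si](C)(C)OC[C@](Cl)(C)[C@@H](Br)CC/C(C)=C/CO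
F4 | step 4 | tert-butyl carbonate of F3 | CC(C)(C)[Si](C)(C)OC[C@](Cl)(C)[C@@H](Br)CC/C(C)=C/COC(=O)OC(C)(C)C
F5 | step 4 | trans-fused cyclic carbonate of ring A (O–C15 equatorial, C19–O) | CC(C)(C)[Si](C)(C)OC[C@]1(C)[C@@H](Br)CC[C@]2(C)OC(=O)OC[C@@H]12
F6 | step 4 | ring A diol with C15 α-equatorial OH and β-axial CH3 | CC(C)(C)[Si](C)(C)OC[C@]1(C)[C@@H](Br)CC[C@](C)(O)[C@H]1CO
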